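**Retrosynthetic overview**
1. Target 15 comes from its tri-O-methyl ether 14 by global O-demethylation; the aryl methyl ethers are the only protecting groups.
2. The pyranone ring is formed last: keto-dioxinone 12 loses acetone to an acylketene that lactonises. 12 comes from Weinreb amide 9 and dioxinone 10.
3. The ethyl group on ring A is installed late by ketone-directed C–H ethylation (Murai) of benzophenone 4, so the ketone is still unhindered in the key step.
4. Key step: aryne acyl-alkylation. 3-Methoxybenzyne inserts into the C(acyl)–CH2 bond of commercial β-keto ester 1, forming the diaryl ketone bond and the benzylic bond of ring B in one operation.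
5. Ring order: rings A and B are bought as arenes (ring B as an aryne precursor); the pyranone ring is built last. The usual Friedel–Crafts or aryl-metal/aldehyde route to the benzophenone is avoided.

Assumption: the target has no stereocentre (it is achiral), so no stereocontrol is needed; it is drawn as the 4-hydroxy-2-pyranone tautomer.

**Route**

Step 1
Reactants: 1 ethyl 3-(2,4-dimethoxyphenyl)-3-oxopropanoate; 2 3-methoxy-2-(trimethylsilyl)phenyl trifluoromethanesulfonate
Product: 4 ethyl 2-[2-(2,4-dimethoxybenzoyl)-3-methoxyphenyl]acetate, via 3-methoxybenzyne 3 (not isolated)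
Conditions: CsF (2.5 equiv), 2 (1.25 equiv), MeCN, 80 °C, 1 h
Reagents that add atoms: none
Why: Fluoride-induced 1,2-elimination gives the aryne, the enolate of 1 adds at the aryne carbon meta to OMe, and the aryl anion formed next to OMe closes onto the ketone and the benzocyclobutenoxide fragments, a formal C–C σ-bond insertion (aryne acyl-alkylation) that places the aroyl group between OMe and CH2CO2Et.

Step 2
Reactants: 4 ethyl 2-[2-(2,4-dimethoxybenzoyl)-3-methoxyphenyl]acetate; 5 ethylene
Product: 6 ethyl 2-[2-(2-ethyl-4,6-dimethoxybenzoyl)-3-methoxyphenyl]acetate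
Conditions: RuH2(CO)(PPh3)3 (6 mol%), ethylene (7 bar), toluene, 135 °C, autoclave
Reagents that add atoms: none
Why: Ketone-directed ortho C–H activation and olefin hydroarylation (Murai reaction) can only occur at C6 of ring A, because ring B has no C–H ortho to the carbonyl and ring A has only this one.

Step 3
Reactants: 6 ethyl 2-[2-(2-ethyl-4,6-dimethoxybenzoyl)-3-methoxyphenyl]acetate; 7 N,O-dimethylhydroxylamine hydrochloride
Product: 9 2-[2-(2-ethyl-4,6-dimethoxybenzoyl)-3-methoxyphenyl]-N-methoxy-N-methylacetamide, via aluminium amide 8 (not isolated)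
Conditions: AlMe3 (3 equiv), 7 (3 equiv), CH2Cl2, 0 °C, then 6, rt to 35 °C; 1 M HCl work-up
Reagents that add atoms: none
Why: Aminolysis of the ester by the aluminium amide (Weinreb amide formation) is reliable for enolisable arylacetates, and the tetra-ortho-substituted diaryl ketone is too hindered to react.

Step 4
Reactants: 9 2-[2-(2-ethyl-4,6-dimethoxybenzoyl)-3-methoxyphenyl]-N-methoxy-N-methylacetamide; 10 2,2,6-trimethyl-4H-1,3-dioxin-4-one
Product: 12 6-{3-[2-(2-ethyl-4,6-dimethoxybenzoyl)-3-methoxyphenyl]-2-oxopropyl}-2,2-dimethyl-4H-1,3-dioxin-4-one, via lithium dienolate 11 (not isolated)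
Conditions: 10 (2.5 equiv), LiN(SiMe3)2 (2.5 equiv), THF, −78 °C; then 9, −78 to −30 °C; 1 M HCl, 0 °C
Reagents that add atoms: none
Why: γ-Acylation of the dioxinone dienolate by the Weinreb amide (vinylogous Claisen-type condensation) stops at the chelated tetrahedral adduct, so the acidic ketone product is released only on quench.

Step 5
Reactants: 12 6-{3-[2-(2-ethyl-4,6-dimethoxybenzoyl)-3-methoxyphenyl]-2-oxopropyl}-2,2-dimethyl-4H-1,3-dioxin-4-one
Product: 14 6-{[2-(2-ethyl-4,6-dimethoxybenzoyl)-3-methoxyphenyl]methyl}-4-hydroxy-2H-pyran-2-one, via acylketene 13 (not isolated)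
Conditions: toluene (0.02 M), 110 °C, 2 h
Reagents that add atoms: none
Why: Thermal retro-[4+2] loss of acetone from the dioxinone gives an acylketene whose δ-keto enol oxygen adds to the ketene (acylketene lactonisation), the standard route to 6-substituted 4-hydroxy-2-pyranones.

Step 6
Reactants: 14 6-{[2-(2-ethyl-4,6-dimethoxybenzoyl)-3-methoxyphenyl]methyl}-4-hydroxy-2H-pyran-2-one
Product: 15 6-{[2-(2-ethyl-4,6-dihydroxybenzoyl)-3-hydroxyphenyl]methyl}-4-hydroxy-2H-pyran-2-one
Conditions: BBr3 (10 equiv), CH2Cl2, −78 °C to rt; then H2O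
Reagents that add atoms: none
Why: Lewis-acid O-demethylation of aryl methyl ethers with BBr3 cleaves the two chelating ortho ethers first and then the para ether, and 4-hydroxy-2-pyranones tolerate the reagent.

**Compound list**
1 | ethyl 3-(2,4-dimethoxyphenyl)-3-oxopropanoate | CCOC(=O)CC(=O)c1ccc(OC)cc1OC | starting material
2 | 3-methoxy-2-(trimethylsilyl)phenyl trifluoromethanesulfonate | COc1cccc(OS(=O)(=O)C(F)(F)F)c1[Si](C)(C)C | starting material
3 | 3-methoxybenzyne | COC1=CC=CC#C1 | intermediate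
4 | ethyl 2-[2-(2,4-dimethoxybenzoyl)-3-methoxyphenyl]acetate | CCOC(=O)Cc1cccc(OC)c1C(=O)c1ccc(OC)cc1OC | intermediate
5 | ethylene | C=C | starting material
6 | ethyl 2-[2-(2-ethyl-4,6-dimethoxybenzoyl)-3-methoxyphenyl]acetate | CCOC(=O)Cc1cccc(OC)c1C(=O)c1c(CC)cc(OC)cc1OC | intermediate
7 | N,O-dimethylhydroxylamine hydrochloride | CNOC.Cl | starting material
8 | chlorido(methyl)aluminium N-methoxy-N-methylamide | CON(C)[Al](C)Cl | intermediate
9 | 2-[2-(2-ethyl-4,6-dimethoxybenzoyl)-3-methoxyphenyl]-N-methoxy-N-methylacetamide | CON(C)C(=O)Cc1cccc(OC)c1C(=O)c1c(CC)cc(OC)cc1OC | intermediate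
10 | 2,2,6-trimethyl-4H-1,3-dioxin-4-one | CC1=CC(=O)OC(C)(C)O1 | starting material
11 | lithium 2,2-dimethyl-6-methylidene-6H-1,3-dioxin-4-olate | [Li+].[O-]C1=CC(=C)OC(C)(C)O1 | intermediate
12 | 6-{3-[2-(2-ethyl-4,6-dimethoxybenzoyl)-3-methoxyphenyl]-2-oxopropyl}-2,2-dimethyl-4H-1,3-dioxin-4-one | CC1(C)OC(=O)C=C(CC(=O)Cc2cccc(OC)c2C(=O)c2c(CC)cc(OC)cc2OC)O1 | intermediate
13 | 6-[2-(2-ethyl-4,6-dimethoxybenzoyl)-3-methoxyphenyl]-3,5-dioxohex-1-en-1-one | O=C=CC(=O)CC(=O)Cc1cccc(OC)c1C(=O)c1c(CC)cc(OC)cc1OC | intermediate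
14 | 6-{[2-(2-ethyl-4,6-dimethoxybenzoyl)-3-methoxyphenyl]methyl}-4-hydroxy-2H-pyran-2-one | CCc1cc(OC)cc(OC)c1C(=O)c1c(OC)cccc1Cc1cc(O)cc(=O)o1 | intermediate
15 | 6-{[2-(2-ethyl-4,6-dihydroxybenzoyl)-3-hydroxyphenyl]methyl}-4-hydroxy-2H-pyran-2-one | CCc1cc(O)cc(O)c1C(=O)c1c(O)cccc1Cc1cc(O)cc(=O)o1 | target

**Totals**
Total step count: 6. Longest linear sequence: 6 steps (1 to 15).

**Steps most likely to fail, with fallbacks**

Step 1 (aryne acyl-alkylation). The aryl anion may be protonated, giving plain α-arylation, or may transfer the ester instead of the electron-rich aroyl group. The fallback sets out from 2 and comes back at 4. The C–OTf bond of 2 is coupled, without fluoride so that no aryne forms, with the Reformatsky reagent BrZnCH2CO2Et (Pd2(dba)3, XPhos, THF, 60 °C) to give ethyl 2-[3-methoxy-2-(trimethylsilyl)phenyl]acetate F1. Its C–Si bond is then replaced in an ipso-Friedel–Crafts acylation with commercial 2,4-dimethoxybenzoyl chloride (AlCl3, CH2Cl2, −20 °C), which gives 4.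

Step 2 (Murai ethylation). The hindered benzophenone may chelate ruthenium poorly, or the ortho C–OMe bonds may be cleaved instead. The fallback sets out from 2 and comes back at 6, bringing the ethyl group in before the ketone is made. Compound 2 is converted as above into ethyl 2-[3-methoxy-2-(trimethylsilyl)phenyl]acetate F1. Commercial 1-(3,5-dimethoxyphenyl)ethanone is hydrogenolysed (H2, Pd/C, cat. HCl, EtOH) to 1-ethyl-3,5-dimethoxybenzene F2. F2 is chlorocarbonylated with oxalyl chloride (AlCl3, CH2Cl2, 0 °C; attack ortho to ethyl and para to OMe) to 2-ethyl-4,6-dimethoxybenzoyl chloride F3. Ipso-acylation of F1 with F3 (AlCl3, CH2Cl2, 0 °C) then gives 6; the linear acylium ion of a 2,6-disubstituted benzoyl chloride is not sterically shielded.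

Step 4 (dienolate acylation). The dienolate may deprotonate the arylacetamide CH2 instead of adding to the amide. The fallback sets out from 9 and comes back at 12, replacing the basic acylation by a Lewis-acid aldol and an oxidation. Amide 9 is reduced (iBu2AlH, THF, −78 °C) to 2-[2-(2-ethyl-4,6-dimethoxybenzoyl)-3-methoxyphenyl]acetaldehyde F4. Dioxinone 10 is silylated (LiN(SiMe3)2, Me3SiCl, THF, −78 °C) to trimethyl[(2,2-dimethyl-6-methylidene-6H-1,3-dioxin-4-yl)oxy]silane F5. A vinylogous Mukaiyama aldol of F4 and F5 (BF3·OEt2, CH2Cl2, −78 °C) gives racemic 6-{3-[2-(2-ethyl-4,6-dimethoxybenzoyl)-3-methoxyphenyl]-2-hydroxypropyl}-2,2-dimethyl-4H-1,3-dioxin-4-one F6. Dess–Martin oxidation (CH2Cl2, rt) erases the carbinol centre and gives 12.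

**Further compounds**
F1 | step 1 | ethyl 2-[3-methoxy-2-(trimethylsilyl)phenyl]acetate | CCOC(=O)Cc1cccc(OC)c1[Si](C)(C)C
F2 | step 2 | 1-ethyl-3,5-dimethoxybenzene | CCc1cc(OC)cc(OC)c1
F3 | step 2 | 2-ethyl-4,6-dimethoxybenzoyl chloride | CCc1cc(OC)cc(OC)c1C(Cl)=O
F4 | step 4 | 2-[2-(2-ethyl-4,6-dimethoxybenzoyl)-3-methoxyphenyl]acetaldehyde | O=CCc1cccc(OC)c1C(=O)c1c(CC)cc(OC)cc1OC
F5 | step 4 | trimethyl[(2,2-dimethyl-6-methylidene-6H-1,3-dioxin-4-yl)oxy]silane | C=C1C=C(O[Si](C)(C)C)OC(C)(C)O1
F6 | step 4 | 6-{3-[2-(2-ethyl-4,6-dimethoxybenzoyl)-3-methoxyphenyl]-2-hydroxypropyl}-2,2-dimethyl-4H-1,3-dioxin-4-one (racemic) | CC1(C)OC(=O)C=C(CC(O)Cc2cccc(OC)c2C(=O)c2c(CC)cc(OC)cc2OC)O1
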